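**Retrosynthetic overview**
- The target is (2S)-7,3',4'-trihydroxyflavan-(4α→8)-(+)-catechin, a 2,4-cis flavan; the lower unit is bought as (+)-catechin and its rings are never opened.
- Last disconnection: the C4–H bond. Hydrogenation of a 4-aryl-flav-3-ene anti to the C2 aryl sets C4 (cis) and removes all benzyl groups in the same step.
- Key ring formation (the only ring made): the upper C-ring closes through O1–C2, the chalcone 2'-OH attacking C-β of a chalcone-derived cation. This is the bond and polarity of the chalcone-to-flavanone closure in flavonoid biosynthesis, here run under chiral-anion control to set C2 (S).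
- The C4–C8 interflavan bond is made before the ring exists, by 1,2-addition of 8-lithiated benzyl-protected catechin to the chalcone carbonyl.
- Order: catechin rings preformed → chalcone → triaryl allylic alcohol → C-ring closure → hydrogenation.

The enantiomer of the acid in step 5 that gives the 2S chromene is fixed in a test run, and the route is written for it.

**Step 1**
Reactants: 1 1-[4-(benzyloxy)-2-hydroxyphenyl]ethan-1-one; 2 3,4-bis(benzyloxy)benzaldehyde
Product: 3 (E)-1-[4-(benzyloxy)-2-hydroxyphenyl]-3-[3,4-bis(benzyloxy)phenyl]prop-2-en-1-one (tri-O-benzylbutein)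
Conditions: KOH (50% aq), EtOH/THF, rt, 24–48 h; then dil. HCl
Reagents that add atoms: none
Why: Claisen–Schmidt aldol condensation gives the E-chalcone under thermodynamic control, and no stereocenter is formed.

**Step 2**
Reactants: 4 (+)-catechin
Product: 5 (2R,3S)-3,5,7-tris(benzyloxy)-2-[3,4-bis(benzyloxy)phenyl]chromane (penta-O-benzylcatechin)
Conditions: BnBr, K2CO3, DMF, rt, 24 h; then NaH (excess), TBAI (cat.), 0 °C → rt
Reagents that add atoms: benzyl bromide, BrCc1ccccc1
Why: Williamson etherification, phenols first with carbonate and then the 3-alkoxide with NaH once no free 4'-phenoxide remains, so C2 and C3 of catechin are untouched.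

**Step 3**
Reactants: 5 penta-O-benzylcatechin
Product: 6 (2R,3S)-3,5,7-tris(benzyloxy)-2-[3,4-bis(benzyloxy)phenyl]-8-bromochromane
Conditions: NBS (1.05 equiv), CH2Cl2, −78 °C → rt
Reagents that add atoms: N-bromosuccinimide, O=C1CCC(=O)N1Br
Why: Electrophilic aromatic bromination of benzylated catechins with NBS goes selectively to C8 of the phloroglucinol ring, and no stereocenter is affected.

**Step 4**
Reactants: 6 8-bromo-penta-O-benzylcatechin; 3 tri-O-benzylbutein
Product: 9 (E)-1-[4-(benzyloxy)-2-hydroxyphenyl]-3-[3,4-bis(benzyloxy)phenyl]-1-(penta-O-benzylcatechin-8-yl)prop-2-en-1-ol (both carbinol epimers; used crude), via 8-lithio-penta-O-benzylcatechin 7 (not isolated), via chalcone sodium phenoxide 8 (not isolated)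
Conditions: 6, n-BuLi, THF, −78 °C; 3, NaH, THF, 0 °C; combine at −78 → −40 °C; then H2O; crude dried azeotropically, no acidic contact
Reagents that add atoms: none
Why: Bromine–lithium exchange followed by 1,2-addition of the aryllithium to the chalcone carbonyl (as its phenoxide) is the classical entry to 4-aryl-flav-3-ene precursors; the new carbinol center forms unselectively but is erased in step 5.

**Step 5**
Reactants: 9 triaryl allylic alcohol
Product: 11 (2S)-7-(benzyloxy)-2-[3,4-bis(benzyloxy)phenyl]-4-(penta-O-benzylcatechin-8-yl)-2H-chromene, via triarylallyl cation 10 (not isolated)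
Conditions: H8-BINOL N-triflylphosphoramide with 3,3'-(2,4,6-iPr3C6H2)2 (10 mol%, whichever enantiomer gives 2S), toluene (0.02 M), −78 °C; minor C2 epimer removed on silica
Reagents that add atoms: none
Why: Proposed new method: the strong chiral acid ionizes the tertiary alcohol to a 1,1,3-triarylallyl (vinylogous quinone-methide) cation held as a contact ion pair, and the only free phenol, the former chalcone 2'-OH, closes O1–C2 at the B-ring terminus inside that ion pair so the counteranion fixes C2 as S; the closest known reaction type is the N-triflylphosphoramide-catalysed asymmetric intramolecular allylic substitution (SN1') of 2-(1-hydroxyallyl)phenols to 2-aryl-2H-chromenes, and what is new is the bulky chiral flavanyl group on the cationic carbon.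

**Step 6**
Reactants: 11 (2S)-4-aryl-2H-chromene
Product: 12 (2S)-7,3',4'-trihydroxyflavan-(4α→8)-(+)-catechin
Conditions: H2 (4 bar), Pd/C, EtOAc, rt; then MeOH, Pd(OH)2/C, H2 (1 bar), rt
Reagents that add atoms: none
Why: Heterogeneous catalytic hydrogenation adds H2 to C3=C4 from the face opposite the C2 aryl, which sets C4 as S (2,4-cis) by substrate control, and hydrogenolysis removes the eight benzyl ethers.

**Compound list**
1 | 1-[4-(benzyloxy)-2-hydroxyphenyl]ethan-1-one | CC(=O)c1ccc(OCc2ccccc2)cc1O | starting material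
2 | 3,4-bis(benzyloxy)benzaldehyde | O=Cc1ccc(OCc2ccccc2)c(OCc2ccccc2)c1 | starting material
3 | (E)-1-[4-(benzyloxy)-2-hydroxyphenyl]-3-[3,4-bis(benzyloxy)phenyl]prop-2-en-1-one | O=C(/C=C/c1ccc(OCc2ccccc2)c(OCc2ccccc2)c1)c1ccc(OCc2ccccc2)cc1O | intermediate
4 | (+)-catechin, (2R,3S)-2-(3,4-dihydroxyphenyl)chromane-3,5,7-triol | Oc1cc(O)c2c(c1)O[C@H](c1ccc(O)c(O)c1)[C@@H](O)C2 | starting material
5 | (2R,3S)-3,5,7-tris(benzyloxy)-2-[3,4-bis(benzyloxy)phenyl]chromane | O(Cc1ccccc1)c1cc(OCc2ccccc2)c2c(c1)O[C@H](c1ccc(OCc3ccccc3)c(OCc3ccccc3)c1)[C@@H](OCc1ccccc1)C2 | intermediate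
6 | (2R,3S)-3,5,7-tris(benzyloxy)-2-[3,4-bis(benzyloxy)phenyl]-8-bromochromane | Brc1c(OCc3ccccc3)cc(OCc3ccccc3)c2c1O[C@H](c1ccc(OCc3ccccc3)c(OCc3ccccc3)c1)[C@@H](OCc1ccccc1)C2 | intermediate
7 | 8-lithio derivative of 5 (aryllithium at C8) | [Li]c1c(OCc3ccccc3)cc(OCc3ccccc3)c2c1O[C@H](c1ccc(OCc3ccccc3)c(OCc3ccccc3)c1)[C@@H](OCc1ccccc1)C2 | intermediate
8 | sodium 2'-phenoxide of chalcone 3 | [Na+].[O-]c1cc(OCc2ccccc2)ccc1C(=O)/C=C/c1ccc(OCc2ccccc2)c(OCc2ccccc2)c1 | intermediate
9 | (E)-1-[4-(benzyloxy)-2-hydroxyphenyl]-3-[3,4-bis(benzyloxy)phenyl]-1-[(2R,3S)-3,5,7-tris(benzyloxy)-2-(3,4-bis(benzyloxy)phenyl)chroman-8-yl]prop-2-en-1-ol, both epimers at the carbinol carbon | OC(/C=C/c1ccc(OCc2ccccc2)c(OCc2ccccc2)c1)(c1ccc(OCc2ccccc2)cc1O)c1c(OCc3ccccc3)cc(OCc3ccccc3)c2c1O[C@H](c1ccc(OCc3ccccc3)c(OCc3ccccc3)c1)[C@@H](OCc1ccccc1)C2 | intermediate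
10 | 1,1,3-triarylallyl cation from 9 (ion pair with the catalyst anion; drawn with the charge at the B-ring benzylic carbon) | Oc1cc(OCc2ccccc2)ccc1C(=C[CH+]c1ccc(OCc2ccccc2)c(OCc2ccccc2)c1)c1c(OCc3ccccc3)cc(OCc3ccccc3)c2c1O[C@H](c1ccc(OCc3ccccc3)c(OCc3ccccc3)c1)[C@@H](OCc1ccccc1)C2 | intermediate
11 | (2S)-7-(benzyloxy)-2-[3,4-bis(benzyloxy)phenyl]-4-[(2R,3S)-3,5,7-tris(benzyloxy)-2-(3,4-bis(benzyloxy)phenyl)chroman-8-yl]-2H-chromene | O(Cc1ccccc1)c1ccc2c(c1)O[C@H](c1ccc(OCc3ccccc3)c(OCc3ccccc3)c1)C=C2c1c(OCc3ccccc3)cc(OCc3ccccc3)c2c1O[C@H](c1ccc(OCc3ccccc3)c(OCc3ccccc3)c1)[C@@H](OCc1ccccc1)C2 | intermediate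
12 | (2S,4S)-2-(3,4-dihydroxyphenyl)-4-[(2R,3S)-2-(3,4-dihydroxyphenyl)-3,5,7-trihydroxychroman-8-yl]chroman-7-ol, 2,4-cis | Oc1ccc2c(c1)O[C@H](c1ccc(O)c(O)c1)C[C@@H]2c1c(O)cc(O)c2c1O[C@H](c1ccc(O)c(O)c1)[C@@H](O)C2 | target

**Totals**
Total step count: 6. Longest linear sequence: 5 (steps 2, 3, 4, 5, 6 from catechin).

**Three steps most likely to fail**

Step 5 (chiral ion-pair ring closure). The cation carries a very bulky, chiral, electron-rich aryl group, so facial control by the anion may be poor, and the product may re-ionize at C2 and erode the ratio. The fallback gives up catalyst control and uses the catechin unit as a built-in resolving handle. It sets out from 9: PPTS in CH2Cl2 at 0 °C closes the ring without facial bias to a roughly 1:1 mixture of 11 and its C2 epimer, the (2R)-chromene F1. The two are diastereomers and are separated by chromatography. F1 is returned to the 1:1 mixture by re-ionization with the same acid at room temperature (reversible C2–O1 heterolysis) and separated again, so the route is rejoined at 11.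

Step 4 (aryllithium addition to the chalcone phenoxide). The phenoxide lowers the electrophilicity of the carbonyl, and the hindered 2,6-dioxygenated aryllithium may add 1,4 or not at all. The fallback removes the phenoxide from the picture. It sets out from 3: the 2'-OH is silylated (TBSCl, imidazole, DMF) to the TBS chalcone F2, which has an ordinary enone carbonyl. Aryllithium 7 then adds 1,2 at −78 °C to give the silyl ether F3. Buffered TBAF (AcOH, THF, 0 °C) frees the phenol and the route is rejoined at 9.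

Step 6 (hydrogenation with global debenzylation). The trisubstituted, doubly ortho-hindered alkene may reduce slowly, leaving time for Pd-mediated double-bond migration to the 4H-chromene (loss of C2) or for cleavage of the allylic C2–O1 bond. The fallback replaces surface hydrogenation by ionic hydrogenation. It sets out from 11: Et3SiH and TFA in CH2Cl2 at −40 °C protonate C3 and deliver hydride to the C4 diarylmethyl cation trans to the C2 aryl, giving the octa-O-benzyl cis-flavan F4. Its benzyl ethers are then removed with H2 and Pd(OH)2/C in THF/MeOH, and the route is rejoined at 12.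

**Further compounds**
F1 | step 5 | (2R)-7-(benzyloxy)-2-[3,4-bis(benzyloxy)phenyl]-4-[(2R,3S)-3,5,7-tris(benzyloxy)-2-(3,4-bis(benzyloxy)phenyl)chroman-8-yl]-2H-chromene (C2 epimer of 11) | O(Cc1ccccc1)c1ccc2c(c1)O[C@@H](c1ccc(OCc3ccccc3)c(OCc3ccccc3)c1)C=C2c1c(OCc3ccccc3)cc(OCc3ccccc3)c2c1O[C@H](c1ccc(OCc3ccccc3)c(OCc3ccccc3)c1)[C@@H](OCc1ccccc1)C2
F2 | step 4 | (E)-1-[4-(benzyloxy)-2-(tert-butyldimethylsilyloxy)phenyl]-3-[3,4-bis(benzyloxy)phenyl]prop-2-en-1-one | O=C(/C=C/c1ccc(OCc2ccccc2)c(OCc2ccccc2)c1)c1ccc(OCc2ccccc2)cc1O[Si](C)(C)C(C)(C)C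
F3 | step 4 | 2'-O-TBS ether of alcohol 9, both carbinol epimers | OC(/C=C/c1ccc(OCc2ccccc2)c(OCc2ccccc2)c1)(c1ccc(OCc2ccccc2)cc1O[Si](C)(C)C(C)(C)C)c1c(OCc3ccccc3)cc(OCc3ccccc3)c2c1O[C@H](c1ccc(OCc3ccccc3)c(OCc3ccccc3)c1)[C@@H](OCc1ccccc1)C2
F4 | step 6 | (2S,4S)-7-(benzyloxy)-2-[3,4-bis(benzyloxy)phenyl]-4-[(2R,3S)-3,5,7-tris(benzyloxy)-2-(3,4-bis(benzyloxy)phenyl)chroman-8-yl]chromane (octa-O-benzyl 12) | O(Cc1ccccc1)c1ccc2c(c1)O[C@H](c1ccc(OCc3ccccc3)c(OCc3ccccc3)c1)C[C@@H]2c1c(OCc3ccccc3)cc(OCc3ccccc3)c2c1O[C@H](c1ccc(OCc3ccccc3)c(OCc3ccccc3)c1)[C@@H](OCc1ccccc1)C2
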